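**Plan**
- **Cuts:** after the side-chain acetyl and the two benzyl groups are removed, ring A is cut at C1–C2 and C1–C6. The pyranone side chain is then cut at C1'–C2', and the ring B chain at its aryl–CH2 bond.
- **Enabling feature:** C2–C6 of ring A, with the oxygen on C2, the methoxy on C4 and the alkyl chain on C6, are the five ring carbons of a 6-alkyl-4-methoxy-2-pyranone. Only C1 and its carboxyl carbon are missing, and these are the CH3 and C=O of the acetate of the ring B carbinol.
- **Forward, fragments:** one epoxide opening gives (R)-undec-10-en-4-ol, which is divided. One part becomes a C11 silyloxy iodide and is joined to 4-methoxy-6-methyl-2-pyranone. The other is acetylated and joined to ring B by B-alkyl Suzuki coupling.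
- **Forward, rings:** ring B and the pyranone ring are bought. Ring A is the only ring made, from the pyranone and the acetate enolate, with the hindered ester already in place. Desilylation, acetylation and hydrogenolysis finish the target.
- **Stereochemistry:** both R carbinol centres come from (R)-2-propyloxirane, and no bond to either centre is broken after step 1.

Key step: step 8

Remark: ring A is numbered from the ester-bearing carbon (C1) through the phenol carbon (C2) and the methoxy carbon (C4) to the alkylated carbon (C6). LiN(iPr)2 is taken from a commercial solution, and protons not shown come from aqueous work-up.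

Step 1
Reactants: 1 6-bromohex-1-ene; 2 (R)-2-propyloxirane
Product: 4 (R)-undec-10-en-4-ol, via hex-5-enylmagnesium bromide 3 (not isolated)
Conditions: Mg, THF, 25–40 °C; then 2, CuI (10 mol %), THF, −30 → 0 °C
Reagents that add atoms: none
Why: Copper-catalysed Grignard opening of a terminal epoxide is an SN2 attack at the unsubstituted CH2, so the C–O bond of the stereocentre is untouched and the R configuration of 2 becomes that of C4 in 4.

Step 2
Reactants: 4 (R)-undec-10-en-4-ol
Product: 5 (R)-tert-butyldimethyl(undec-10-en-4-yloxy)silane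
Conditions: TBSCl, imidazole, DMF, rt
Reagents that add atoms: tert-butyldimethylsilyl chloride (TBSCl), CC(C)(C)[Si](C)(C)Cl
Why: Imidazole-promoted silylation of a secondary alcohol is routine, takes place at oxygen with retention, and gives an ether that withstands boranes, lithium amides and enolates.

Step 3
Reactants: 5 (R)-tert-butyldimethyl(undec-10-en-4-yloxy)silane
Product: 7 (R)-8-(tert-butyldimethylsilyloxy)undecan-1-ol, via B-alkyl-9-BBN adduct 6 (not isolated)
Conditions: 9-BBN, THF, 0 °C → rt; then NaOH, H2O2, H2O, 0 °C → rt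
Reagents that add atoms: hydrogen peroxide, OO
Why: Brown hydroboration–oxidation with the bulky 9-BBN places boron on the terminal carbon (anti-Markovnikov), and alkaline peroxide exchanges it for hydroxyl without harming the silyl ether.

Step 4
Reactants: 7 (R)-8-(tert-butyldimethylsilyloxy)undecan-1-ol
Product: 8 (R)-tert-butyl[(11-iodoundecan-4-yl)oxy]dimethylsilane
Conditions: I2, PPh3, imidazole, CH2Cl2, 0 °C → rt
Reagents that add atoms: iodine, II
Why: In this Appel-type iodination (Garegg–Samuelsson conditions) the primary alcohol is activated as its oxyphosphonium salt and displaced by iodide in an SN2 step, while imidazole buffers the medium so that the silyl ether survives.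

Step 5
Reactants: 9 4-methoxy-6-methyl-2H-pyran-2-one; 8 (R)-tert-butyl[(11-iodoundecan-4-yl)oxy]dimethylsilane
Product: 11 6-[(9R)-9-(tert-butyldimethylsilyloxy)dodecyl]-4-methoxy-2H-pyran-2-one, via lithiated pyranone 10 (not isolated)
Conditions: 9 (1.5 equiv), LiN(iPr)2, THF–DMPU, −78 °C; then 8, −78 → −20 °C
Reagents that add atoms: none
Why: Lateral (vinylogous) deprotonation of the 6-methyl group of 4-methoxy-2-pyranones by a lithium amide, followed by SN2 alkylation of the exocyclic carbanion with primary iodides, is established pyranone chemistry; the dipolar cosolvent speeds the displacement and the excess of cheap 9 limits a second alkylation.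

Step 6
Reactants: 4 (R)-undec-10-en-4-ol
Product: 12 (R)-undec-10-en-4-yl acetate
Conditions: Ac2O, pyridine, DMAP (cat.), CH2Cl2, rt
Reagents that add atoms: acetic anhydride, CC(=O)OC(C)=O
Why: DMAP-catalysed acetylation acylates the oxygen without breaking the C–O bond, so the R configuration is retained and the two carbons that become C1 and the ester carbonyl of ring A are installed.

Step 7
Reactants: 12 (R)-undec-10-en-4-yl acetate; 13 1,3-bis(benzyloxy)-5-bromobenzene
Product: 15 (R)-11-[3,5-bis(benzyloxy)phenyl]undecan-4-yl acetate, via B-alkyl-9-BBN adduct 14 (not isolated)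
Conditions: 9-BBN, THF, 0 °C → rt; then 13, Pd(OAc)2 (3 mol %), SPhos (6 mol %), K3PO4·H2O, THF, 40 °C
Reagents that add atoms: none
Why: Anti-Markovnikov hydroboration with 9-BBN, which leaves esters alone, is followed by B-alkyl Suzuki–Miyaura coupling (oxidative addition of zerovalent palladium into 13, transmetalation of the borate, reductive elimination), forming the aryl–CH2 bond under a phosphate base mild enough for a secondary acetate.

Step 8
Reactants: 15 (R)-11-[3,5-bis(benzyloxy)phenyl]undecan-4-yl acetate; 11 6-[(9R)-9-(tert-butyldimethylsilyloxy)dodecyl]-4-methoxy-2H-pyran-2-one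
Product: 20 (R)-11-[3,5-bis(benzyloxy)phenyl]undecan-4-yl 6-[(9R)-9-(tert-butyldimethylsilyloxy)dodecyl]-2-hydroxy-4-methoxybenzoate, via lithium enolate 16 (not isolated), via dichlorocerium enolate 17 (not isolated), via open-chain dioxo enoate 18 (not isolated), via aldol adduct 19 (not isolated)
Conditions: 15 (2 equiv), LiN(iPr)2 (2 equiv), THF, −78 °C; CeCl3 (anhydrous, 2 equiv), −78 °C; 11 (1 equiv), −78 → −30 °C; AcOH; then DBU, −30 °C → rt
Reagents that add atoms: none
Why: Proposed new method: the acetate of 15 is deprotonated to 16 and passed to cerium (17), the enolate carbon adds to the lactone carbonyl (pyranone C2) of 11, and the tetrahedral adduct opens at the ring oxygen, at the latest on acidification, to the (4E)-5-methoxy-3,7-dioxo-4-enoate 18, in which C3 and C6 stay cis on the enol-ether double bond because they were ring neighbours in 11. DBU then ionises the doubly activated CH2 of 18 (the former acetyl methyl, future C1), which attacks the C7 ketone (former pyranone C6, future C6 of ring A) in a 6-exo-trig aldol closure, favoured whether the nucleophile is counted as enolexo through the ester or enolendo through the C3 ketone, and the aldol 19 loses the former ring oxygen as water (E1cB) and tautomerises to the phenol 20, so that C1–C2 and C1–C6 are made and ring A is closed in one operation. The closest known reaction types are the crossed Claisen addition of acetate enolates to esters and lactones, the conversion of pyrylium salts and 2-pyranones into benzenes by carbon nucleophiles, and the base-induced aldol aromatisation of 3,5,7-tricarbonyl esters to resorcylates; their union on a 4-alkoxy-2-pyranone with a plain acetate enolate is what has not been shown. No stereocentre remains from the step (the two centres of 19 vanish on aromatisation), and the two carbinol centres lie away from every acidic position and keep their R configuration. The addition must occur at the carbonyl and not at C4, at C6 or at the side-chain CH2 protons: C4 and C6 are fully substituted and each carries an oxygen donor, the acidic site is a secondary CH2 and no longer a methyl group, and an oxophilic, weakly basic trivalent cerium counter-ion at −78 °C without dipolar cosolvent is the established means of favouring carbonyl addition over enolisation and conjugate addition. In the closure the CH2 between ester and ketone is by far the most acidic carbon of 18, so it and not C8 is the nucleophile, the rival C6-to-ester Claisen closure would have to expel a hindered secondary alkoxide, and closure through oxygen back to a 2H-pyranol is reversible and drains into the aromatic product.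

Step 9
Reactants: 20 (R)-11-[3,5-bis(benzyloxy)phenyl]undecan-4-yl 6-[(9R)-9-(tert-butyldimethylsilyloxy)dodecyl]-2-hydroxy-4-methoxybenzoate
Product: 21 (R)-11-[3,5-bis(benzyloxy)phenyl]undecan-4-yl 2-hydroxy-6-[(9R)-9-hydroxydodecyl]-4-methoxybenzoate
Conditions: HF·pyridine, pyridine, THF, 0 °C → rt
Reagents that add atoms: none
Why: Fluoride-driven cleavage of the Si–O bond frees the secondary alcohol with retention and leaves the benzyl ethers, the benzoate and the phenol alone.

Step 10
Reactants: 21 (R)-11-[3,5-bis(benzyloxy)phenyl]undecan-4-yl 2-hydroxy-6-[(9R)-9-hydroxydodecyl]-4-methoxybenzoate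
Product: 23 (R)-11-[3,5-bis(benzyloxy)phenyl]undecan-4-yl 6-[(9R)-9-acetoxydodecyl]-2-hydroxy-4-methoxybenzoate, via diacetate 22 (not isolated)
Conditions: Ac2O, pyridine, DMAP (cat.), CH2Cl2, rt; evaporate; then K2CO3 (cat.), MeOH–THF, 0 °C
Reagents that add atoms: acetic anhydride, CC(=O)OC(C)=O
Why: DMAP-catalysed acetylation esterifies the carbinol (retention, the C–O bond is not broken) and the chelated phenol, and the carbonate-catalysed transesterification that follows removes only the aryl acetate, whose phenoxide is a far better leaving group than a secondary alkoxide, so that all material converges on 23.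

Step 11
Reactants: 23 (R)-11-[3,5-bis(benzyloxy)phenyl]undecan-4-yl 6-[(9R)-9-acetoxydodecyl]-2-hydroxy-4-methoxybenzoate
Product: 24 5'-methoxy-integracin A
Conditions: H2 (1 atm), Pd/C, EtOAc, rt
Reagents that add atoms: none
Why: Catalytic hydrogenolysis cleaves the two benzylic C–O bonds of the aryl benzyl ethers, and nothing else in 23 (arenes, alkyl esters, aryl methyl ether) is reducible under one atmosphere of hydrogen at room temperature.

**Compound list**
1 | 6-bromohex-1-ene | C=CCCCCBr | starting material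
2 | (R)-2-propyloxirane | CCC[C@@H]1CO1 | starting material
3 | hex-5-enylmagnesium bromide | C=CCCCC[Mg]Br | intermediate
4 | (R)-undec-10-en-4-ol | CCC[C@@H](O)CCCCCC=C | intermediate
5 | (R)-tert-butyldimethyl(undec-10-en-4-yloxy)silane | CCC[C@H](CCCCCC=C)O[Si](C)(C)C(C)(C)C | intermediate
6 | 9-[(8R)-8-(tert-butyldimethylsilyloxy)undecyl]-9-borabicyclo[3.3.1]nonane | CCC[C@H](CCCCCCCB1C2CCCC1CCC2)O[Si](C)(C)C(C)(C)C | intermediate
7 | (R)-8-(tert-butyldimethylsilyloxy)undecan-1-ol | CCC[C@H](CCCCCCCO)O[Si](C)(C)C(C)(C)C | intermediate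
8 | (R)-tert-butyl[(11-iodoundecan-4-yl)oxy]dimethylsilane | CCC[C@H](CCCCCCCI)O[Si](C)(C)C(C)(C)C | intermediate
9 | 4-methoxy-6-methyl-2H-pyran-2-one | COC1=CC(=O)OC(C)=C1 | starting material
10 | (4-methoxy-2-oxo-2H-pyran-6-yl)methyllithium (delocalised dienolate) | [Li+].[CH2-]C1=CC(OC)=CC(=O)O1 | intermediate
11 | 6-[(9R)-9-(tert-butyldimethylsilyloxy)dodecyl]-4-methoxy-2H-pyran-2-one | COC1=CC(=O)OC(CCCCCCCC[C@@H](CCC)O[Si](C)(C)C(C)(C)C)=C1 | intermediate
12 | (R)-undec-10-en-4-yl acetate | CC(=O)O[C@H](CCC)CCCCCC=C | intermediate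
13 | 1,3-bis(benzyloxy)-5-bromobenzene | Brc1cc(OCc2ccccc2)cc(OCc2ccccc2)c1 | starting material
14 | (R)-11-(9-borabicyclo[3.3.1]nonan-9-yl)undecan-4-yl acetate | CC(=O)O[C@H](CCC)CCCCCCCB1C2CCCC1CCC2 | intermediate
15 | (R)-11-[3,5-bis(benzyloxy)phenyl]undecan-4-yl acetate | CC(=O)O[C@H](CCC)CCCCCCCc1cc(OCc2ccccc2)cc(OCc2ccccc2)c1 | intermediate
16 | lithium enolate of 15 | [Li]OC(=C)O[C@H](CCC)CCCCCCCc1cc(OCc2ccccc2)cc(OCc2ccccc2)c1 | intermediate
17 | dichlorocerium enolate of 15 | Cl[Ce](Cl)OC(=C)O[C@H](CCC)CCCCCCCc1cc(OCc2ccccc2)cc(OCc2ccccc2)c1 | intermediate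
18 | (R)-11-[3,5-bis(benzyloxy)phenyl]undecan-4-yl (4E,16R)-16-(tert-butyldimethylsilyloxy)-5-methoxy-3,7-dioxononadec-4-enoate | CCC[C@H](CCCCCCCCC(=O)C/C(OC)=C\C(=O)CC(=O)O[C@H](CCC)CCCCCCCc1cc(OCc2ccccc2)cc(OCc2ccccc2)c1)O[Si](C)(C)C(C)(C)C | intermediate
19 | (R)-11-[3,5-bis(benzyloxy)phenyl]undecan-4-yl 2-[(9R)-9-(tert-butyldimethylsilyloxy)dodecyl]-2-hydroxy-4-methoxy-6-oxocyclohex-4-ene-1-carboxylate (mixture at the two transient ring centres) | CCC[C@H](CCCCCCCCC1(O)CC(OC)=CC(=O)C1C(=O)O[C@H](CCC)CCCCCCCc1cc(OCc2ccccc2)cc(OCc2ccccc2)c1)O[Si](C)(C)C(C)(C)C | intermediate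
20 | (R)-11-[3,5-bis(benzyloxy)phenyl]undecan-4-yl 6-[(9R)-9-(tert-butyldimethylsilyloxy)dodecyl]-2-hydroxy-4-methoxybenzoate | CCC[C@H](CCCCCCCCc1cc(OC)cc(O)c1C(=O)O[C@H](CCC)CCCCCCCc1cc(OCc2ccccc2)cc(OCc2ccccc2)c1)O[Si](C)(C)C(C)(C)C | intermediate
21 | (R)-11-[3,5-bis(benzyloxy)phenyl]undecan-4-yl 2-hydroxy-6-[(9R)-9-hydroxydodecyl]-4-methoxybenzoate | CCC[C@@H](O)CCCCCCCCc1cc(OC)cc(O)c1C(=O)O[C@H](CCC)CCCCCCCc1cc(OCc2ccccc2)cc(OCc2ccccc2)c1 | intermediate
22 | (R)-11-[3,5-bis(benzyloxy)phenyl]undecan-4-yl 2-acetoxy-6-[(9R)-9-acetoxydodecyl]-4-methoxybenzoate | CCC[C@H](CCCCCCCCc1cc(OC)cc(OC(C)=O)c1C(=O)O[C@H](CCC)CCCCCCCc1cc(OCc2ccccc2)cc(OCc2ccccc2)c1)OC(C)=O | intermediate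
23 | (R)-11-[3,5-bis(benzyloxy)phenyl]undecan-4-yl 6-[(9R)-9-acetoxydodecyl]-2-hydroxy-4-methoxybenzoate | CCC[C@H](CCCCCCCCc1cc(OC)cc(O)c1C(=O)O[C@H](CCC)CCCCCCCc1cc(OCc2ccccc2)cc(OCc2ccccc2)c1)OC(C)=O | intermediate
24 | 5'-methoxy-integracin A, (R)-11-(3,5-dihydroxyphenyl)undecan-4-yl 6-[(9R)-9-acetoxydodecyl]-2-hydroxy-4-methoxybenzoate | CCC[C@H](CCCCCCCCc1cc(OC)cc(O)c1C(=O)O[C@H](CCC)CCCCCCCc1cc(O)cc(O)c1)OC(C)=O | target

**Total steps:** 11.
**Longest linear sequence:** 9 (steps 1, 2, 3, 4, 5, 8, 9, 10, 11).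

**Steps most likely to fail**

1. **Step 8.**
   - What may go wrong:
     - Proton transfer from the side-chain CH2 of the pyranone to the enolate would stop the reaction.
     - Conjugate attack at C4 or C6 may take the place of carbonyl addition.
     - A second enolate may add to the ketone once the ring has opened.
     - The DBU stage may close through oxygen instead of carbon.
   - Fallback (known chemistry): ring A is bought instead of made. It sets out from 8 and 15 and comes back at 20. Commercial 2,4-dihydroxy-6-methylbenzoic acid is condensed with acetone (TFAA, TFA) to 7-hydroxy-2,2,5-trimethyl-4H-benzo[d][1,3]dioxin-4-one F1. O-methylation (MeI, K2CO3, acetone) gives 7-methoxy-2,2,5-trimethyl-4H-benzo[d][1,3]dioxin-4-one F2. Lateral lithiation of the 5-methyl group (LiN(iPr)2, THF, −78 °C) and alkylation with 8 gives 5-[(9R)-9-(tert-butyldimethylsilyloxy)dodecyl]-7-methoxy-2,2-dimethyl-4H-benzo[d][1,3]dioxin-4-one F3. Separately, 15 is methanolysed (K2CO3, MeOH) to (R)-11-[3,5-bis(benzyloxy)phenyl]undecan-4-ol F4. Its sodium alkoxide (NaH, THF, 0 °C → rt) opens the tied-back dioxinone carbonyl of F3 with loss of the acetonide carbon unit, giving 20 with the C2 phenol free.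

2. **Step 5.**
   - What may go wrong:
     - Displacement by the delocalised anion may be slow, so that proton exchange between product and anion leads to double alkylation.
     - The anion may attack through ring carbon C3.
     - The iodide may suffer base-induced elimination.
   - Fallback: carbonyl addition replaces SN2 alkylation. It sets out from 7 and 10 and comes back at 11. Oxidation of 7 (Dess–Martin periodinane, CH2Cl2) gives (R)-8-(tert-butyldimethylsilyloxy)undecanal F5. The anion 10 adds to it at −78 °C to give 6-[(9R)-9-(tert-butyldimethylsilyloxy)-2-hydroxydodecyl]-4-methoxy-2H-pyran-2-one F6, as a mixture at the new carbinol carbon. MsCl and Et3N convert this into (9R)-9-(tert-butyldimethylsilyloxy)-1-(4-methoxy-2-oxo-2H-pyran-6-yl)dodecan-2-yl methanesulfonate F7. DBU eliminates it to 6-[(1E,9R)-9-(tert-butyldimethylsilyloxy)dodec-1-enyl]-4-methoxy-2H-pyran-2-one F8. Hydrogenation (H2, Pd/C, EtOAc, stopped after one equivalent) saturates the side-chain alkene and gives 11.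

3. **Step 10.**
   - What may go wrong:
     - The methanolysis may not discriminate fully between the two acetates, so that the side-chain acetate is lost or the aryl acetate is only partly cleaved.
   - Fallback: the phenol is masked, so no selectivity is needed. It sets out from 20 and comes back at 24. Benzylation of 20 (BnBr, Cs2CO3, DMF, 50 °C) gives (R)-11-[3,5-bis(benzyloxy)phenyl]undecan-4-yl 2-(benzyloxy)-6-[(9R)-9-(tert-butyldimethylsilyloxy)dodecyl]-4-methoxybenzoate F9. HF·pyridine gives (R)-11-[3,5-bis(benzyloxy)phenyl]undecan-4-yl 2-(benzyloxy)-6-[(9R)-9-hydroxydodecyl]-4-methoxybenzoate F10. Acetylation (Ac2O, DMAP, pyridine) gives (R)-11-[3,5-bis(benzyloxy)phenyl]undecan-4-yl 6-[(9R)-9-acetoxydodecyl]-2-(benzyloxy)-4-methoxybenzoate F11. Hydrogenolysis of all three benzyl ethers (H2, Pd/C, EtOAc) gives 24.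

**Further compounds**
F1 | step 8 | 7-hydroxy-2,2,5-trimethyl-4H-benzo[d][1,3]dioxin-4-one | Cc1cc(O)cc2OC(C)(C)OC(=O)c12
F2 | step 8 | 7-methoxy-2,2,5-trimethyl-4H-benzo[d][1,3]dioxin-4-one | Cc1cc(OC)cc2OC(C)(C)OC(=O)c12
F3 | step 8 | 5-[(9R)-9-(tert-butyldimethylsilyloxy)dodecyl]-7-methoxy-2,2-dimethyl-4H-benzo[d][1,3]dioxin-4-one | CCC[C@H](CCCCCCCCc1cc(OC)cc2OC(C)(C)OC(=O)c12)O[Si](C)(C)C(C)(C)C
F4 | step 8 | (R)-11-[3,5-bis(benzyloxy)phenyl]undecan-4-ol | CCC[C@@H](O)CCCCCCCc1cc(OCc2ccccc2)cc(OCc2ccccc2)c1
F5 | step 5 | (R)-8-(tert-butyldimethylsilyloxy)undecanal | CCC[C@H](CCCCCCC=O)O[Si](C)(C)C(C)(C)C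
F6 | step 5 | 6-[(9R)-9-(tert-butyldimethylsilyloxy)-2-hydroxydodecyl]-4-methoxy-2H-pyran-2-one | CCC[C@H](CCCCCCC(O)CC1=CC(OC)=CC(=O)O1)O[Si](C)(C)C(C)(C)C
F7 | step 5 | (9R)-9-(tert-butyldimethylsilyloxy)-1-(4-methoxy-2-oxo-2H-pyran-6-yl)dodecan-2-yl methanesulfonate | CCC[C@H](CCCCCCC(CC1=CC(OC)=CC(=O)O1)OS(C)(=O)=O)O[Si](C)(C)C(C)(C)C
F8 | step 5 | 6-[(1E,9R)-9-(tert-butyldimethylsilyloxy)dodec-1-enyl]-4-methoxy-2H-pyran-2-one | CCC[C@H](CCCCCC/C=C/C1=CC(OC)=CC(=O)O1)O[Si](C)(C)C(C)(C)C
F9 | step 10 | (R)-11-[3,5-bis(benzyloxy)phenyl]undecan-4-yl 2-(benzyloxy)-6-[(9R)-9-(tert-butyldimethylsilyloxy)dodecyl]-4-methoxybenzoate | CCC[C@H](CCCCCCCCc1cc(OC)cc(OCc2ccccc2)c1C(=O)O[C@H](CCC)CCCCCCCc1cc(OCc2ccccc2)cc(OCc2ccccc2)c1)O[Si](C)(C)C(C)(C)C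
F10 | step 10 | (R)-11-[3,5-bis(benzyloxy)phenyl]undecan-4-yl 2-(benzyloxy)-6-[(9R)-9-hydroxydodecyl]-4-methoxybenzoate | CCC[C@@H](O)CCCCCCCCc1cc(OC)cc(OCc2ccccc2)c1C(=O)O[C@H](CCC)CCCCCCCc1cc(OCc2ccccc2)cc(OCc2ccccc2)c1
F11 | step 10 | (R)-11-[3,5-bis(benzyloxy)phenyl]undecan-4-yl 6-[(9R)-9-acetoxydodecyl]-2-(benzyloxy)-4-methoxybenzoate | CCC[C@H](CCCCCCCCc1cc(OC)cc(OCc2ccccc2)c1C(=O)O[C@H](CCC)CCCCCCCc1cc(OCc2ccccc2)cc(OCc2ccccc2)c1)OC(C)=O
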